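## Retrosynthetic overview

1. Structural feature: the only stereocentre, C2, carries O1 and C1' of ring B. It lies two bonds from C4, a ring A benzylic CH2 para to O7. Restoring a carbonyl at C4 flattens ring C into a chromone whose C2 is an electrophilic enone terminus. Each prenyl (C8, C2') is ortho to a phenol oxygen (O7, O3') whose second ortho carbon (C6, C4') is already oxygenated.
2. Late disconnections: the 4'-O-MOM group is removed last. Before that, both prenyl C–C bonds are traced back together through a double aromatic Claisen shift to the 7,3'-bis(1,1-dimethylallyl) ether, made from the 7,3'-diphenol by propargylation and semihydrogenation.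
3. Central disconnection: C2–C1', by enantioselective rhodium-catalysed conjugate addition of a ring B boronic acid (from 5-bromosalicylaldehyde) to 7-benzyloxy-6-methoxychromone (from isovanillin). The C4 oxygen is then removed via alcohol, acetate and hydrogenolysis, together with both benzyl groups, while no alkene is present.
4. Ring order: rings A and B are bought as benzenes. Ring C is closed first as the achiral chromone (O1–C2 bond, addition–elimination on an enaminone). Ring B is attached in the key step, and no further ring is formed.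

Key step: step 10

Assumption: the (S)-configured biaryl bisphosphine is taken to deliver the aryl group to the chromone face that gives 2S, by analogy with its known sense on cyclic enones. If the configurational check on 17 shows the opposite, the (R)-ligand is used and nothing else changes.

## Route

Step 1
Reactants: 1 isovanillin
Product: 2 3-benzyloxy-4-methoxybenzaldehyde
Conditions: BnBr, K2CO3, DMF, rt to 50 °C
Reagents that add atoms: benzyl bromide, BrCc1ccccc1
Why: Williamson ether synthesis on the only phenol masks the future O7 with a group that can later be removed by hydrogenolysis.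

Step 2
Reactants: 2 3-benzyloxy-4-methoxybenzaldehyde
Product: 4 3-benzyloxy-4-methoxyphenol, via aryl formate 3 (not isolated)
Conditions: mCPBA, CH2Cl2, rt; aq. NaHCO3 wash; then K2CO3 (cat.), MeOH, rt
Reagents that add atoms: 3-chloroperoxybenzoic acid, OOC(=O)c1cccc(Cl)c1
Why: In this Baeyer–Villiger (Dakin-type) oxidation the electron-rich aryl group para to OMe migrates in preference to hydride, and methanolysis of the formate frees the phenol that becomes O1.

Step 3
Reactants: 4 3-benzyloxy-4-methoxyphenol
Product: 6 1-(4-benzyloxy-2-hydroxy-5-methoxyphenyl)ethanone, via aryl acetate 5 (not isolated)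
Conditions: Ac2O (1.2 equiv), BF3·OEt2, 0 to 45 °C; aq. NaOAc work-up
Reagents that add atoms: acetic anhydride, CC(=O)OC(C)=O
Why: O-acetylation followed by BF3-promoted Fries rearrangement should place the acetyl group ortho to the phenol and para to the benzyloxy group, because the other ortho carbon is wedged between two oxygens, and the trioxygenated ring reacts at a temperature low enough to spare the benzyl ether.

Step 4
Reactants: 6 1-(4-benzyloxy-2-hydroxy-5-methoxyphenyl)ethanone
Product: 7 (E)-1-(4-benzyloxy-2-hydroxy-5-methoxyphenyl)-3-(dimethylamino)prop-2-en-1-one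
Conditions: DMF dimethyl acetal, toluene, 95 °C
Reagents that add atoms: N,N-dimethylformamide dimethyl acetal, COC(OC)N(C)C
Why: Condensation of the methyl ketone with the formamide acetal (enaminone formation) adds the one carbon that becomes C2, while the chelated ortho phenol stays free.

Step 5
Reactants: 7 (E)-1-(4-benzyloxy-2-hydroxy-5-methoxyphenyl)-3-(dimethylamino)prop-2-en-1-one
Product: 8 7-benzyloxy-6-methoxychromone
Conditions: conc. HCl, CH2Cl2, rt to reflux
Reagents that add atoms: none
Why: Acid-mediated chromone synthesis, in which the phenol adds 6-endo to the protonated enaminone and dimethylamine is expelled, closes ring C as a flat achiral vinylogous ester.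

Step 6
Reactants: 9 5-bromosalicylaldehyde
Product: 10 5-bromo-2-(methoxymethoxy)benzaldehyde
Conditions: MOMCl, K2CO3, DMF, 0 °C to rt
Reagents that add atoms: chloromethyl methyl ether, COCCl
Why: O-alkylation of the phenol para to bromine installs an acetal on the future O4' that cannot migrate to a neighbouring phenoxide and tolerates organolithium, hydride, hydrogenation and heat.

Step 7
Reactants: 10 5-bromo-2-(methoxymethoxy)benzaldehyde
Product: 12 5-bromo-2-(methoxymethoxy)phenol, via aryl formate 11 (not isolated)
Conditions: mCPBA, CH2Cl2, rt to reflux; aq. NaHCO3 wash; then K2CO3 (cat.), MeOH, rt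
Reagents that add atoms: 3-chloroperoxybenzoic acid, OOC(=O)c1cccc(Cl)c1
Why: Baeyer–Villiger (Dakin-type) oxidation with aryl migration assisted by the ortho alkoxy group, followed by formate methanolysis, creates the second catechol oxygen (future O3') already differentiated from O4'.

Step 8
Reactants: 12 5-bromo-2-(methoxymethoxy)phenol
Product: 13 2-benzyloxy-4-bromo-1-(methoxymethoxy)benzene
Conditions: BnBr, K2CO3, DMF, rt
Reagents that add atoms: benzyl bromide, BrCc1ccccc1
Why: Williamson ether synthesis gives O3' the same hydrogenolysable group as O7, so both Claisen sites can be unmasked together.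

Step 9
Reactants: 13 2-benzyloxy-4-bromo-1-(methoxymethoxy)benzene
Product: 16 3-benzyloxy-4-(methoxymethoxy)phenylboronic acid, via aryllithium 14 (not isolated), via lithium aryltriisopropoxyborate 15 (not isolated)
Conditions: n-BuLi, THF, −78 °C; B(OiPr)3, −78 to 0 °C; 1 M HCl to pH 5, 0 °C
Reagents that add atoms: triisopropyl borate, CC(C)OB(OC(C)C)OC(C)C; water, O
Why: Bromine–lithium exchange at −78 °C outruns MOM-directed deprotonation and benzyl ether rearrangement, and trapping with the borate ester followed by brief cold hydrolysis gives the boronic acid with the acetal intact.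

Step 10
Reactants: 8 7-benzyloxy-6-methoxychromone; 16 3-benzyloxy-4-(methoxymethoxy)phenylboronic acid
Product: 17 (2S)-7,3'-bis(benzyloxy)-6-methoxy-4'-(methoxymethoxy)flavanone
Conditions: [Rh(OH)(cod)]2 (1.5 mol %), (S)-MeO-F12-BIPHEP [(S)-2,2'-bis{bis(3,4,5-trifluorophenyl)phosphino}-6,6'-dimethoxy-1,1'-biphenyl] (3.3 mol %), 16 (1.5 equiv), toluene/H2O 10:1, 25 °C
Reagents that add atoms: none
Why: Transmetalation of 16 to the hydroxo complex of monovalent rhodium gives a ligand-bound aryl–rhodium species, the C2=C3 bond of 8 coordinates and inserts with aryl transfer to C2, and water protonates the resulting oxa-π-allyl rhodium enolate to release 17 and regenerate Rh–OH. The closest known reaction type is the Hayashi–Miyaura asymmetric 1,4-addition of arylboronic acids, which is established for chromones as a route to 2-arylchroman-4-ones. No ring is closed because ring C already exists, and the only bond formed is C2–C1'. The new C2 stereocentre is controlled solely by the axially chiral bisphosphine, whose (S) form should block the face leading to 2R, since both partners are flat and achiral. The step needs 1,4- over 1,2-addition, which the vinylogous ester polarisation of the chromone and the soft aryl–rhodium nucleophile provide, and it needs the product not to racemise by retro-oxa-Michael opening, which the base-free two-phase medium at room temperature provides. The boronic acid has no ortho substituent and neither partner carries an alkene, so insertion is unhindered and nothing else competes for the metal.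

Step 11
Reactants: 17 (2S)-7,3'-bis(benzyloxy)-6-methoxy-4'-(methoxymethoxy)flavanone
Product: 18 (2S,4S)-7,3'-bis(benzyloxy)-6-methoxy-4'-(methoxymethoxy)flavan-4-ol
Conditions: NaBH4, THF/MeOH, −10 to 0 °C
Reagents that add atoms: none
Why: Borohydride reduction by axial attack on the half-chair with the C2 aryl group equatorial should give mainly the 2,4-cis (4S) alcohol; this centre is erased two steps later, and the low temperature keeps reduction faster than base-induced opening of ring C.

Step 12
Reactants: 18 (2S,4S)-7,3'-bis(benzyloxy)-6-methoxy-4'-(methoxymethoxy)flavan-4-ol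
Product: 19 (2S,4S)-7,3'-bis(benzyloxy)-6-methoxy-4'-(methoxymethoxy)flavan-4-yl acetate
Conditions: Ac2O, pyridine, DMAP (cat.), CH2Cl2, 0 °C to rt
Reagents that add atoms: acetic anhydride, CC(=O)OC(C)=O
Why: DMAP-catalysed acylation makes the C4 oxygen a better leaving group for hydrogenolysis without any acid, so the MOM acetal and the C2–O1 bond never meet ionising conditions.

Step 13
Reactants: 19 (2S,4S)-7,3'-bis(benzyloxy)-6-methoxy-4'-(methoxymethoxy)flavan-4-yl acetate
Product: 20 (2S)-7,3'-dihydroxy-6-methoxy-4'-(methoxymethoxy)flavan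
Conditions: H2 (1 atm), 10% Pd/C, EtOAc, rt
Reagents that add atoms: none
Why: Catalytic hydrogenolysis under neutral conditions should cleave both O-benzyl groups and the doubly activated C4 acetate (benzylic and para to O7), while the hindered, ring-constrained C2–O1 bond should persist as it does when benzylated catechins are debenzylated.

Step 14
Reactants: 20 (2S)-7,3'-dihydroxy-6-methoxy-4'-(methoxymethoxy)flavan; 21 3-chloro-3-methylbut-1-yne (two equivalents incorporated)
Product: 22 (2S)-6-methoxy-4'-(methoxymethoxy)-7,3'-bis(2-methylbut-3-yn-2-yloxy)flavan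
Conditions: 21 (3 equiv), CuCl2·2H2O (2 mol %), DBU (3 equiv), MeCN, 0 °C to rt
Reagents that add atoms: none
Why: Copper-catalysed O-alkylation of phenols with a tertiary propargylic chloride forms the hindered tertiary aryl ethers that direct displacement cannot, and C2 is safe under DBU because masked O4' cannot generate a para-quinone methide.

Step 15
Reactants: 22 (2S)-6-methoxy-4'-(methoxymethoxy)-7,3'-bis(2-methylbut-3-yn-2-yloxy)flavan
Product: 23 (2S)-6-methoxy-4'-(methoxymethoxy)-7,3'-bis(2-methylbut-3-en-2-yloxy)flavan
Conditions: H2 (1 atm), Pd/CaCO3 poisoned with Pb(OAc)2 (Lindlar catalyst), quinoline, EtOAc, rt, stopped after uptake of 2 equiv H2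
Reagents that add atoms: none
Why: Lindlar semihydrogenation stops both terminal alkynes at the alkene stage, and the poisoned catalyst is too weak to cleave the allylic or benzylic C–O bonds.

Step 16
Reactants: 23 (2S)-6-methoxy-4'-(methoxymethoxy)-7,3'-bis(2-methylbut-3-en-2-yloxy)flavan
Product: 24 (2S)-7,3'-dihydroxy-6-methoxy-4'-(methoxymethoxy)-8,2'-diprenylflavan
Conditions: PhNEt2 (degassed), 130 °C, Ar
Reagents that add atoms: none
Why: In this double aromatic Claisen rearrangement each 1,1-dimethylallyl ether bonds its CH2 terminus by a [3,3] shift to the one hydrogen-bearing ortho carbon (C8, as C6 holds OMe; C2', as C4' holds OMOM), rearomatisation makes each shift irreversible, the basic solvent suppresses ether ionisation and chroman closure, and no bond at C2 is involved.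

Step 17
Reactants: 24 (2S)-7,3'-dihydroxy-6-methoxy-4'-(methoxymethoxy)-8,2'-diprenylflavan
Product: 25 (2S)-7,3',4'-trihydroxy-6-methoxy-8,2'-diprenylflavan (CNP0214453.1)
Conditions: p-TsOH·H2O (10 mol %), degassed MeOH, rt to 40 °C, Ar
Reagents that add atoms: none
Why: Acid-catalysed acetal exchange with methanol should remove the phenolic MOM group, which is the most acid-labile function and sits next to a free hydroxyl, faster than the trisubstituted alkenes are protonated or the C2–O1 bond ionises.

## Compound list

1 | isovanillin (3-hydroxy-4-methoxybenzaldehyde) | COc1ccc(C=O)cc1O | starting material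
2 | 3-benzyloxy-4-methoxybenzaldehyde | COc1ccc(C=O)cc1OCc1ccccc1 | intermediate
3 | 3-benzyloxy-4-methoxyphenyl formate | COc1ccc(OC=O)cc1OCc1ccccc1 | intermediate
4 | 3-benzyloxy-4-methoxyphenol | COc1ccc(O)cc1OCc1ccccc1 | intermediate
5 | 3-benzyloxy-4-methoxyphenyl acetate | COc1ccc(OC(C)=O)cc1OCc1ccccc1 | intermediate
6 | 1-(4-benzyloxy-2-hydroxy-5-methoxyphenyl)ethanone | CC(=O)c1cc(OC)c(OCc2ccccc2)cc1O | intermediate
7 | (E)-1-(4-benzyloxy-2-hydroxy-5-methoxyphenyl)-3-(dimethylamino)prop-2-en-1-one | CN(C)/C=C/C(=O)c1cc(OC)c(OCc2ccccc2)cc1O | intermediate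
8 | 7-benzyloxy-6-methoxychromone | COc1cc2C(=O)C=COc2cc1OCc1ccccc1 | intermediate
9 | 5-bromosalicylaldehyde | O=Cc1cc(Br)ccc1O | starting material
10 | 5-bromo-2-(methoxymethoxy)benzaldehyde | COCOc1ccc(Br)cc1C=O | intermediate
11 | 5-bromo-2-(methoxymethoxy)phenyl formate | COCOc1ccc(Br)cc1OC=O | intermediate
12 | 5-bromo-2-(methoxymethoxy)phenol | COCOc1ccc(Br)cc1O | intermediate
13 | 2-benzyloxy-4-bromo-1-(methoxymethoxy)benzene | COCOc1ccc(Br)cc1OCc1ccccc1 | intermediate
14 | 3-benzyloxy-4-(methoxymethoxy)phenyllithium | [Li]c1ccc(OCOC)c(OCc2ccccc2)c1 | intermediate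
15 | lithium [3-benzyloxy-4-(methoxymethoxy)phenyl]triisopropoxyborate | [Li+].CC(C)O[B-](OC(C)C)(OC(C)C)c1ccc(OCOC)c(OCc2ccccc2)c1 | intermediate
16 | 3-benzyloxy-4-(methoxymethoxy)phenylboronic acid | COCOc1ccc(B(O)O)cc1OCc1ccccc1 | intermediate
17 | (2S)-7,3'-bis(benzyloxy)-6-methoxy-4'-(methoxymethoxy)flavanone | COc1cc2c(cc1OCc1ccccc1)O[C@H](c1ccc(OCOC)c(OCc3ccccc3)c1)CC2=O | intermediate
18 | (2S,4S)-7,3'-bis(benzyloxy)-6-methoxy-4'-(methoxymethoxy)flavan-4-ol (2,4-cis) | COc1cc2c(cc1OCc1ccccc1)O[C@H](c1ccc(OCOC)c(OCc3ccccc3)c1)C[C@@H]2O | intermediate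
19 | (2S,4S)-7,3'-bis(benzyloxy)-6-methoxy-4'-(methoxymethoxy)flavan-4-yl acetate | COc1cc2c(cc1OCc1ccccc1)O[C@H](c1ccc(OCOC)c(OCc3ccccc3)c1)C[C@@H]2OC(C)=O | intermediate
20 | (2S)-7,3'-dihydroxy-6-methoxy-4'-(methoxymethoxy)flavan | COc1cc2c(cc1O)O[C@H](c1ccc(OCOC)c(O)c1)CC2 | intermediate
21 | 3-chloro-3-methylbut-1-yne | CC(C)(Cl)C#C | starting material
22 | (2S)-6-methoxy-4'-(methoxymethoxy)-7,3'-bis(2-methylbut-3-yn-2-yloxy)flavan | COc1cc2c(cc1OC(C)(C)C#C)O[C@H](c1ccc(OCOC)c(OC(C)(C)C#C)c1)CC2 | intermediate
23 | (2S)-6-methoxy-4'-(methoxymethoxy)-7,3'-bis(2-methylbut-3-en-2-yloxy)flavan | COc1cc2c(cc1OC(C)(C)C=C)O[C@H](c1ccc(OCOC)c(OC(C)(C)C=C)c1)CC2 | intermediate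
24 | (2S)-7,3'-dihydroxy-6-methoxy-4'-(methoxymethoxy)-8,2'-diprenylflavan | COc1cc2c(c(CC=C(C)C)c1O)O[C@H](c1ccc(OCOC)c(O)c1CC=C(C)C)CC2 | intermediate
25 | (2S)-7,3',4'-trihydroxy-6-methoxy-8,2'-diprenylflavan (CNP0214453.1) | COc1cc2c(c(CC=C(C)C)c1O)O[C@H](c1ccc(O)c(O)c1CC=C(C)C)CC2 | target

## Step count and risks

Total step count: 17.
Longest linear sequence: 13 steps (steps 1–5, then 10–17). The boronic acid branch (steps 6–9) joins at step 10.

Steps most likely to fail:

1. Step 16 (double Claisen).
   - What may go wrong: the tertiary allyl groups may be lost by heterolysis or retro-ene cleavage before the shift. On ring B the group may also migrate through the blocked C4' and a Cope shift to the para carbon C6', because C2' is crowded by the chroman substituent.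
   - Fallback, from 20 back to 24: diol 20 would be O-allylated (allyl bromide, K2CO3, acetone) to (2S)-7,3'-bis(allyloxy)-6-methoxy-4'-(methoxymethoxy)flavan F1, whose primary ethers cannot ionise. Heating in PhNEt2 at about 190 °C should give (2S)-8,2'-diallyl-7,3'-dihydroxy-6-methoxy-4'-(methoxymethoxy)flavan F2, with the small allyl terminus entering the crowded ortho carbons. Olefin cross-metathesis with excess 2-methylbut-2-ene (second-generation Grubbs catalyst, RuCl2(H2IMes)(PCy3)(=CHPh), CH2Cl2, 40 °C) would then convert both allyl groups into prenyl groups and rejoin the route at 24.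

2. Step 10 (key conjugate addition).
   - What may go wrong: insertion into the electron-rich 6,7-dioxygenated chromone may be sluggish and overtaken by protodeboronation, or enantiopurity may erode through reversible opening of ring C.
   - Fallback, from 13 and 6 back to 18: aryllithium 14, made from 13 as in step 9, would be quenched with DMF to give 3-benzyloxy-4-(methoxymethoxy)benzaldehyde F3. Claisen–Schmidt condensation with ketone 6 (KOH, EtOH) would give (E)-1-(4-benzyloxy-2-hydroxy-5-methoxyphenyl)-3-[3-benzyloxy-4-(methoxymethoxy)phenyl]prop-2-en-1-one F4. Oxa-Michael cyclisation (NaOAc, EtOH, reflux) would give racemic 7,3'-bis(benzyloxy)-6-methoxy-4'-(methoxymethoxy)flavanone F5.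
   - Kinetic resolution by Noyori-type asymmetric transfer hydrogenation (RuCl[(S,S)-TsDPEN](p-cymene), HCO2H/Et3N, EtOAc, rt) should reduce the 2S ketone selectively to the cis alcohol 18. The unreacted (2R)-7,3'-bis(benzyloxy)-6-methoxy-4'-(methoxymethoxy)flavanone F6 can be racemised with base and recycled.

3. Step 17 (final MOM cleavage).
   - What may go wrong: acid may close the ortho-prenylphenols onto their alkenes, the C2–O1 bond may ionise once the para 4'-hydroxyl is free, and the catechol may oxidise in air.
   - Fallback, from 22 back to 25: the acetal would be exchanged while only acid-tolerant alkynes are present. Compound 22 with p-TsOH (cat.) in MeOH would give (2S)-4'-hydroxy-6-methoxy-7,3'-bis(2-methylbut-3-yn-2-yloxy)flavan F7. TBSCl and imidazole in DMF would give (2S)-4'-(tert-butyldimethylsilyloxy)-6-methoxy-7,3'-bis(2-methylbut-3-yn-2-yloxy)flavan F8.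
   - Semihydrogenation as in step 15 would give (2S)-4'-(tert-butyldimethylsilyloxy)-6-methoxy-7,3'-bis(2-methylbut-3-en-2-yloxy)flavan F9. Rearrangement as in step 16 would give (2S)-4'-(tert-butyldimethylsilyloxy)-7,3'-dihydroxy-6-methoxy-8,2'-diprenylflavan F10; any silyl shift between O4' and O3' at this stage is harmless. Near-neutral fluoride (Et3N·3HF, THF, 0 °C) would then release 25 without acid.

## Further compounds

F1 | step 16 | (2S)-7,3'-bis(allyloxy)-6-methoxy-4'-(methoxymethoxy)flavan | COc1cc2c(cc1OCC=C)O[C@H](c1ccc(OCOC)c(OCC=C)c1)CC2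
F2 | step 16 | (2S)-8,2'-diallyl-7,3'-dihydroxy-6-methoxy-4'-(methoxymethoxy)flavan | COc1cc2c(c(CC=C)c1O)O[C@H](c1ccc(OCOC)c(O)c1CC=C)CC2
F3 | step 10 | 3-benzyloxy-4-(methoxymethoxy)benzaldehyde | COCOc1ccc(C=O)cc1OCc1ccccc1
F4 | step 10 | (E)-1-(4-benzyloxy-2-hydroxy-5-methoxyphenyl)-3-[3-benzyloxy-4-(methoxymethoxy)phenyl]prop-2-en-1-one | COc1cc(C(=O)/C=C/c2ccc(OCOC)c(OCc3ccccc3)c2)c(O)cc1OCc1ccccc1
F5 | step 10 | racemic 7,3'-bis(benzyloxy)-6-methoxy-4'-(methoxymethoxy)flavanone | COc1cc2c(cc1OCc1ccccc1)OC(c1ccc(OCOC)c(OCc3ccccc3)c1)CC2=O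
F6 | step 10 | (2R)-7,3'-bis(benzyloxy)-6-methoxy-4'-(methoxymethoxy)flavanone | COc1cc2c(cc1OCc1ccccc1)O[C@@H](c1ccc(OCOC)c(OCc3ccccc3)c1)CC2=O
F7 | step 17 | (2S)-4'-hydroxy-6-methoxy-7,3'-bis(2-methylbut-3-yn-2-yloxy)flavan | COc1cc2c(cc1OC(C)(C)C#C)O[C@H](c1ccc(O)c(OC(C)(C)C#C)c1)CC2
F8 | step 17 | (2S)-4'-(tert-butyldimethylsilyloxy)-6-methoxy-7,3'-bis(2-methylbut-3-yn-2-yloxy)flavan | COc1cc2c(cc1OC(C)(C)C#C)O[C@H](c1ccc(O[Si](C)(C)C(C)(C)C)c(OC(C)(C)C#C)c1)CC2
F9 | step 17 | (2S)-4'-(tert-butyldimethylsilyloxy)-6-methoxy-7,3'-bis(2-methylbut-3-en-2-yloxy)flavan | COc1cc2c(cc1OC(C)(C)C=C)O[C@H](c1ccc(O[Si](C)(C)C(C)(C)C)c(OC(C)(C)C=C)c1)CC2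
F10 | step 17 | (2S)-4'-(tert-butyldimethylsilyloxy)-7,3'-dihydroxy-6-methoxy-8,2'-diprenylflavan | COc1cc2c(c(CC=C(C)C)c1O)O[C@H](c1ccc(O[Si](C)(C)C(C)(C)C)c(O)c1CC=C(C)C)CC2
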